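Monomer in chains after 2.5 d is what Anna and Ben dispute for Tuesday's, Thursday's and Saturday's, flasks that differ in temperature.

all flasks: free monomer 0.050 M

| flask | transfer agent | pre-initiator | temperature | remark | time |
|---|---|---|---|---|---|
| green | 2.5 mM | 1 mM | −20 °C | run made earlier |  |
| red | 3.8 mM | 1 mM | 0 °C | run made earlier |  |
| grey | 5 mM | 2 mM | −20 °C | run made earlier |  |
| Tuesday's | 5.00 mM | 1.0 mM | −15 °C |  | 2.5 d |
| Thursday's | 5.00 mM | 1.0 mM | 0 °C |  | 2.5 d |
| Saturday's | 5.00 mM | 1.0 mM | 15 °C |  | 2.5 d |

green run (percent of the free monomer charged)

| time / d | monomer in chains / % | free monomer / % |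
|---|---|---|
| 0.417 | 0.3 | 100.0 |
| 0.833 | 0.4 | 99.4 |
| 1.25 | 0.1 | 99.7 |
| 1.67 | 0.9 | 99.6 |
| 2.00 | 0.4 | 99.5 |
| 2.50 | 0.9 | 99.2 |

red run (percent of the free monomer charged)

| time / h | monomer in chains / % | free monomer / % |
|---|---|---|
| 2.00 | 0 | 100.0 |
| 6.00 | 1.3 | 99.1 |
| 10.0 | 3.5 | 96.4 |
| 15.0 | 11.1 | 88.7 |
| 25.0 | 33.6 | 67.3 |
| 30.0 | 45.5 | 53.8 |

grey run (percent of the free monomer charged)

| time / d | monomer in chains / % | free monomer / % |
|---|---|---|
| 0.500 | 0.4 | 100.3 |
| 1.04 | 0 | 100.3 |
| 1.67 | 0.6 | 99.4 |
| 2.08 | 1.2 | 99.1 |
| 2.50 | 1.8 | 98.3 |

(scatter of a reading: 0.3 percentage points)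

* the flask that comes out highest in amount of monomer in chains, in percent of the free monomer charged, or "all alike" when all lie within 1.5 percentage points (Tuesday's / Thursday's / Saturday's / all alike)
* monomer in chains at the end, in percent of the free monomer charged, Tuesday's
* monomer in chains at the end, in percent of the free monomer charged, Thursday's
* monomer in chains at the end, in percent of the free monomer charged, Saturday's

- what was read earlier has a scatter of 0.3 percentage points, one standard deviation
- candidate steps: free monomer + initiator -> living end + monomer in chains; free monomer + living end -> monomer in chains + living end; living end + transfer agent -> dead chain; pre-initiator -> initiator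

Anna holds a plain first-order view: a steady number of living ends takes the same fraction of free monomer in each equal time. Red, at Thursday's temperature, keeps 53.8% after 30.0 h, so she squares that fraction for twice the time and gives Thursday's 71.1%.

Ben answers that red's curve bends upward. The logarithm of the free monomer left grew 5.17-fold from 15.0 h to 30.0 h, so he sees living ends still piling up after a lag (induction period). The same step gives him 95.9% for Thursday's.

For the other flasks Ben compares clocks. Green at −20 °C stands at 99.2% free monomer after 2.50 d, and red at 0 °C stands at 99.1% after 6.00 h, which gives 10.0. This is his clock factor (shift factor), the time a colder flask needs to reach a given share of free monomer divided by the time a warmer flask needs for that share. Ben takes the curve to keep its shape between the two temperatures, and a ratio taken at one share then leaves that shape out. It is a reading and carries the scatter, and Ben takes the difference in transfer agent as unimportant this early.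

Spreading the factor evenly over the degrees, Ben counts Tuesday's 2.5 d as 10.7 h on red's clock, and red's readings there give about 4.52%. Saturday's counts as 337 h, far past red's last reading, so he ranks it highest.

The forecast sides with Ben, naming Saturday's highest with 5%, 88% and 98% for Tuesday's, Thursday's and Saturday's, on the ground that “living ends accumulate slowly from the pre-initiator, through initiator”, though its Thursday's lies below his.

The flasks give 4.89% for Tuesday's, 84.5% for Thursday's and 98.8% for Saturday's, so Saturday's comes out highest.

    free monomer + initiator → living end + monomer in chains (k = 3.70 × 10⁻⁴ M⁻¹ s⁻¹, Ea = 61.0 kJ mol⁻¹)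
    free monomer + living end → monomer in chains + living end, rate k2*[living end]*[free monomer] (k = 0.130 M⁻¹ s⁻¹, Ea = 42.0 kJ mol⁻¹)
    living end + transfer agent → dead chain (kL = 0.00200 M⁻¹ s⁻¹, Ea = 65.0 kJ mol⁻¹)
    pre-initiator → initiator (k = 2.70 × 10⁻⁶ s⁻¹, Ea = 95.0 kJ mol⁻¹)
    (constants at 0 °C)

Thursday's goes against Anna, yet her view fits its second half, where living ends stand at 8.36 × 10⁻⁵ M after 1.25 d and 8.73 × 10⁻⁵ M after 2.50 d. The half-conversion times of Thursday's and Saturday's give a clock factor of 4.49, against 5.62 reckoned. For the repeat of Saturday's at −10 °C, the clock gives 19.0 h, where red reads about 20.0%, and that flask gives 20.0%. The largest single effect on the gap between Saturday's and Tuesday's is what temperature does to the turning of pre-initiator into initiator: without it the gap falls from 94 percentage points to 22 points.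

(Readings and results stem from a simulated flask for substances that don't exist, and the scatter is random.)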